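**Assumptions.**
- 3,4-Bis(benzyloxy)phenylboronic acid (5) is taken as a catalogue compound.
- The sense of induction of the diene ligand in step 3 is assigned by analogy with cyclic enones. It is to be confirmed on 6; the other ligand antipode is equally available.

## The problem

The target is a B-type biflavanoid, mesquitol-(4α→8)-catechin. A (2R,3S)-catechin unit is joined through its C8 to C4 of a (2R,3S,4S) 7,8,3′,4′-tetrahydroxyflavan-3-ol unit. There are five stereocentres, three of them contiguous on the upper pyran ring, and ten free hydroxyls.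

The lower unit can be bought as (+)-catechin. The upper unit cannot, so its pyran ring must be built in any case. The open question is whether it is built before or after the C4–C8 bond.

That bond must go to C8 and not C6 of the catechin A ring. It must end trans to the upper C3–OH. C4 is a diarylmethine flanked on the catechin side by two ortho oxygens (C7–O and O1), so bond formation at an sp3 C4 is hindered.

The upper A ring has no 5-oxygen. A C4 benzylic cation, on which the usual interflavan coupling relies, is stabilised only by the para 7-oxygen. It forms less readily than in the phloroglucinol series, and acid strong enough to form it also reopens the interflavan bond of the product.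

The feature used here lies in the upper ring O1–C2–C3–C4–C4a–C8a. H-4 and the C3 oxygen are cis to each other and both trans to the C2 aryl group. They are therefore the elements of H–OH added suprafacially across a C3=C4 double bond from the face away from the C2 aryl. C4 carries two aryl carbons (C4a and catechin C8) and C3 none, so such an alkene is biased for oxygen at C3. C2 can thus control C3 and C4 in one event.

The catechol and pyrogallol-type rings oxidise readily above neutral pH, and the benzylic C2–O1 bonds and the interflavan bond are acid-labile. All phenols therefore travel as benzyl ethers and are released last under neutral conditions.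

## Retrosynthesis

**17 ⇒ 16.** The nine O–CH2Ph bonds are cut. Benzyl is chosen because one neutral hydrogenolysis releases every oxygen without acid (interflavan bond) or base (pyrogallol ring). Silyl or acyl phenol protection would not survive the organometallic steps. 16 already has the full skeleton and all five stereocentres. The forward step must only spare the benzylic C2–O1 bonds.

**16 ⇒ 14.** The bonds cut are C3–O and C4–H of the upper pyran ring, not C4–C8. The neighbouring cut (C4–C8 at an sp3 C4) asks one reaction to form a hindered diarylmethine bond and to choose site and face at once. This cut asks only that H and OH be added cis across C3=C4, anti to the C2 aryl. 14 has one stereocentre in the upper ring where 16 has three, and no C3 oxygen. The forward reaction is a hydroboration–oxidation with boron at C3 and facial control from C2.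

**14 ⇒ 7 + 11.** The bond cut is C4–C8, now between two sp2 carbons. The route becomes convergent with halves of similar size. The site on the catechin is fixed by the position of bromine in 11, and the coupling carries no stereochemistry. A cut at C4–C4a would need the upper A ring as the organometal and a more elaborate catechin partner. The forward reaction is a cross-coupling of the di-ortho-oxygenated arylmetal 13 (from 11) with the alkenyl triflate 7, leaving C2 untouched.

**7 ⇒ 6 ⇒ 4 + 5.** The O–S bond of the enol triflate is cut, then the C2–aryl bond. Ketone 6 can enolise only toward C3. Cutting C2–aryl returns the flat chromone 4 and the catalogue boronic acid 5, and makes C2 the one centre set by a catalyst. The neighbouring cut O1–C2 (oxa-Michael closure of a chalcone) is reversible and harder to make selective. The forward reaction is an enantioselective 1,4-arylation giving (2S)-6.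

**4 ⇒ 2 ⇒ 1.** O1–C2 and C2–C3 (one carbon) are cut, then two O–benzyl bonds. Acetophenone 1 already holds O1, C4, C3 and the 7,8-dioxygen pattern of the upper A ring. Its chelated 2′-OH stays free in the benzylation and becomes O1. The forward reactions are a selective double benzylation, a one-carbon condensation and ring closure.

**11 ⇒ 10 ⇒ 9 ⇒ 8.** C8–Br is cut, then five O–benzyl bonds. Both stereocentres of the lower unit are bought with (+)-catechin 8. The forward reactions must brominate C8 rather than C6 and benzylate without epimerising C2.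

## Roads not taken

**Alternative 1:** The cut is C4–C8 at an sp3 C4, the way proanthocyanidins are usually assembled. The protected upper flavan-3-ol A1 is oxidised at C4 in the presence of an alcohol to the C4 ether A2. A Lewis acid ionises A2 to the C4 benzylic cation, which C8 of 9 or 10 attacks in a Friedel–Crafts reaction. The chosen plan is better for three reasons.
- A1 is not purchasable. It must first be made by reagent-controlled dihydroxylation and ring closure in about as many steps as the whole upper half here, and then needs two more operations at C4.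
- The cation has only the para 7-oxygen as donor (the 8-oxygen is meta). Ionisation therefore needs conditions under which the product's own interflavan bond and the cation's self-condensation compete, and the nucleophile must be used in excess.
- Site (C8 against C6) and face (trans to the C3 substituent, less secure for 2,3-trans than for 2,3-cis units) are both left to substrate bias in one SN1 event. Here the site is fixed by bromine and the face by a concerted addition next to C2.

**Alternative 2:** The cut is C4–C4a with C4 set first. Enone A3, which carries the catechin unit on its β-carbon, undergoes Rh-catalysed asymmetric conjugate arylation with the A-ring boronic acid A4. Unmasking of the ortho oxygen and cyclodehydration give the flav-2-ene A5. Hydroboration of A5 would set C2 and C3 from C4. This is the mirror image of the chosen relay, and it is weaker.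
- The catalyst must set a diarylmethine next to a 2,6-dioxygenated aryl: a hindered β-carbon, or in the reverse polarity a di-ortho-substituted boronic acid prone to protodeboronation.
- A4 needs an orthogonally protected ortho oxygen and several steps of its own.
- A5 is an acid-labile enol ether.
- The chosen plan places the catalyst-controlled event at an unhindered chromone C2 with a catalogue boronic acid, and sets the crowded C4 by delivery of hydrogen instead of carbon.

**Alternative 3:** The cut is O1–C2 and C3–C4 at once. Benzhydrol A6, from 12 and a salicylaldehyde, is ionised to the o-quinone methide A7, which undergoes a hetero-Diels–Alder reaction with a B-ring alkene. This is the shortest conceivable ring construction, but the connectivity does not fit.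
- The methide carbon (future C4) bonds to the nucleophilic terminus of the dienophile.
- A β-alkoxystyrene is polarised by its oxygen, so its aryl-bearing carbon bonds to C4 and its oxygen-bearing carbon to O1. That gives a 2-alkoxy-3-arylchroman skeleton.
- A plain styrene gives the flavan skeleton without the C3 oxygen, which cannot be introduced afterwards.
- The absolute configuration at C4 would still need an external catalyst.

Key step: step 9

## Route

**Step 1**
Reactants: 1 2′,3′,4′-trihydroxyacetophenone (gallacetophenone)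
Product: 2 1-[3,4-bis(benzyloxy)-2-hydroxyphenyl]ethanone
Conditions: BnBr (2.1 equiv), K2CO3 (2.2 equiv), acetone, reflux, Ar
Reagents that add atoms: benzyl bromide, BrCc1ccccc1
Why: Williamson etherification; the 2′-OH is hydrogen-bonded to the acetyl carbonyl and is the least reactive, so two equivalents of halide should take the 4′- and 3′-oxygens only.

**Step 2**
Reactants: 2 1-[3,4-bis(benzyloxy)-2-hydroxyphenyl]ethanone
Product: 4 7,8-bis(benzyloxy)-4H-chromen-4-one, via enaminone 3 (not isolated)
Conditions: Me2NCH(OMe)2 (2 equiv), toluene, 100 °C; evaporate; conc. HCl, CH2Cl2, rt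
Reagents that add atoms: N,N-dimethylformamide dimethyl acetal, COC(OC)N(C)C
Why: Condensation of the methyl ketone with the amide acetal gives the enaminone; acid then promotes addition of the phenol to the β-carbon and loss of dimethylamine (standard enaminone chromone synthesis). Aryl benzyl ethers tolerate brief HCl at rt.

**Step 3**
Reactants: 4 7,8-bis(benzyloxy)-4H-chromen-4-one; 5 3,4-bis(benzyloxy)phenylboronic acid
Product: 6 (2S)-7,8-bis(benzyloxy)-2-[3,4-bis(benzyloxy)phenyl]chroman-4-one
Conditions: 5 (2.5 equiv), [RhCl(C2H4)2]2 (2.5 mol%), (S,S)-Ph-bod* (5.5 mol%), aq KOH (0.3 equiv), dioxane/H2O 10:1, 40 °C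
Reagents that add atoms: none
Why: Rh-catalysed asymmetric 1,4-addition of an arylboronic acid to a chromone (Hayashi–Miyaura reaction); the aryl–Rh species inserts C2=C3 and water protonates the Rh enolate. C2 is set by the chiral diene: the antipode that gives (S)-3-arylcyclohexanones should deliver the aryl to the C3-si face and give (2S). Catalytic base and low temperature keep the product from retro-oxa-Michael racemisation.

**Step 4**
Reactants: 6 (2S)-7,8-bis(benzyloxy)-2-[3,4-bis(benzyloxy)phenyl]chroman-4-one
Product: 7 (2S)-7,8-bis(benzyloxy)-2-[3,4-bis(benzyloxy)phenyl]-2H-chromen-4-yl trifluoromethanesulfonate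
Conditions: KHMDS (1.1 equiv), THF, −78 °C; PhNTf2 (1.2 equiv), −78 → −30 °C
Reagents that add atoms: N-phenylbis(trifluoromethanesulfonimide), FC(F)(F)S(=O)(=O)N(c1ccccc1)S(=O)(=O)C(F)(F)F
Why: Kinetic enolate formation and O-sulfonylation (enol triflate synthesis); only C3 is enolisable. At −78 °C the ring C2–O1 bond is poorly aligned with the enolate π system, so β-elimination of the phenoxide should not compete and C2 is not touched.

**Step 5**
Reactants: 8 (+)-catechin
Product: 9 (2R,3S)-5,7-bis(benzyloxy)-2-[3,4-bis(benzyloxy)phenyl]chroman-3-ol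
Conditions: BnBr (4.3 equiv), K2CO3 (4.5 equiv), DMF, −10 °C → rt, Ar
Reagents that add atoms: benzyl bromide, BrCc1ccccc1
Why: Williamson etherification of the four phenols; carbonate does not deprotonate the C3 alcohol, and low temperature limits C-benzylation and C2 epimerisation.

**Step 6**
Reactants: 9 (2R,3S)-5,7-bis(benzyloxy)-2-[3,4-bis(benzyloxy)phenyl]chroman-3-ol
Product: 10 (2R,3S)-3,5,7-tris(benzyloxy)-2-[3,4-bis(benzyloxy)phenyl]chromane
Conditions: NaH (1.5 equiv), BnBr (1.3 equiv), DMF, 0 °C → rt
Reagents that add atoms: benzyl bromide, BrCc1ccccc1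
Why: Alkoxide benzylation; with every phenol capped no quinone-methide pathway remains for epimerisation at C2.

**Step 7**
Reactants: 10 (2R,3S)-3,5,7-tris(benzyloxy)-2-[3,4-bis(benzyloxy)phenyl]chromane
Product: 11 (2R,3S)-3,5,7-tris(benzyloxy)-2-[3,4-bis(benzyloxy)phenyl]-8-bromochromane
Conditions: NBS (1.05 equiv), CH2Cl2, −78 °C → rt
Reagents that add atoms: N-bromosuccinimide, BrN1C(=O)CCC1=O
Why: Electrophilic aromatic bromination; in 5,7-dialkoxyflavans C8 is the more reactive of the two free A-ring positions, the established selectivity for benzylated catechins.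

**Step 8**
Reactants: 11 (2R,3S)-3,5,7-tris(benzyloxy)-2-[3,4-bis(benzyloxy)phenyl]-8-bromochromane; 7 (2S)-7,8-bis(benzyloxy)-2-[3,4-bis(benzyloxy)phenyl]-2H-chromen-4-yl trifluoromethanesulfonate
Product: 14 (2S)-7,8-bis(benzyloxy)-2-[3,4-bis(benzyloxy)phenyl]-4-[(2R,3S)-3,5,7-tris(benzyloxy)-2-(3,4-bis(benzyloxy)phenyl)chroman-8-yl]-2H-chromene, via aryllithium 12 (not isolated), via arylzinc chloride 13 (not isolated)
Conditions: 11 (1.3 equiv), n-BuLi (1.3 equiv), THF, −78 °C; ZnCl2 (1.4 equiv), −78 °C → rt; 7 (1.0 equiv), Pd2(dba)3 (2.5 mol%), SPhos (10 mol%), THF, 45 °C, dark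
Reagents that add atoms: n-butyllithium, [Li]CCCC (lithium in 12 only); zinc chloride, Cl[Zn]Cl (zinc and chlorine in 13 only)
Why: Bromine–lithium exchange, transmetalation to zinc and Negishi coupling with an alkenyl triflate. The C4–C8 bond forms between two sp2 carbons, so no stereocentre arises and the site on the catechin is fixed by the bromide. A dialkylbiarylphosphine ligand is chosen for the di-ortho-substituted arylzinc.

**Step 9**
Reactants: 14 (2S)-7,8-bis(benzyloxy)-2-[3,4-bis(benzyloxy)phenyl]-4-[(2R,3S)-3,5,7-tris(benzyloxy)-2-(3,4-bis(benzyloxy)phenyl)chroman-8-yl]-2H-chromene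
Product: 16 (2R,3S,4S)-7,8-bis(benzyloxy)-2-[3,4-bis(benzyloxy)phenyl]-4-[(2R,3S)-3,5,7-tris(benzyloxy)-2-(3,4-bis(benzyloxy)phenyl)chroman-8-yl]chroman-3-ol, via C3-alkylborane 15 (not isolated)
Conditions: BH3·THF (5 equiv), THF, 0 °C → rt, dark; then 3 M NaOH, 30% H2O2, 0 °C → rt
Reagents that add atoms: borane–tetrahydrofuran, B.C1CCOC1 (boron in 15 only); hydrogen peroxide, OO
Why: Borane adds across C3=C4 of the 2H-chromene through the four-centre transition state, boron to C3 and hydrogen to C4, and alkaline peroxide then replaces boron by oxygen with retention; this is hydroboration–oxidation, the reaction by which flav-3-enes are converted into 2,3-trans-flavan-3-ols. Regiochemistry: C4 carries two aryl carbons (C4a, para to the 7-benzyloxy donor, and catechin C8) and C3 only hydrogen, so both sterics and the polarisation of the 1,1-diarylalkene send boron to C3. No ring is closed. C3 is set by approach of the borane to the face of the heterocycle opposite the C2 aryl group, which sits on the carbon next to the site of C–B bond formation (1,2-induction). C4 is set in the same event because hydrogen is delivered suprafacially with boron: H-4 ends cis to the C3 oxygen, so the catechin substituent ends on the face of the C2 aryl and trans to the hydroxyl, giving the 2,3-trans-3,4-trans (2R,3S,4S) array from the single (2S) centre of 14. The only selectivity needed is facial, and the C2 stereocentre adjacent to C3 secures it; the twisted catechin ring flanks C4 on both faces and can rotate about the C4–C8 bond, so it should slow the addition without reversing the C2 bias. Low temperature and prompt oxidation limit β-elimination of the C3 borane across C2–O1.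

**Step 10**
Reactants: 16 (2R,3S,4S)-7,8-bis(benzyloxy)-2-[3,4-bis(benzyloxy)phenyl]-4-[(2R,3S)-3,5,7-tris(benzyloxy)-2-(3,4-bis(benzyloxy)phenyl)chroman-8-yl]chroman-3-ol
Product: 17 (2R,3S,4S)-2-(3,4-dihydroxyphenyl)-4-[(2R,3S)-2-(3,4-dihydroxyphenyl)-3,5,7-trihydroxychroman-8-yl]chromane-3,7,8-triol (CNP0231186.1)
Conditions: H2 (1 atm), 20% Pd(OH)2/C, THF/MeOH/H2O 20:20:1, rt; filtration under Ar, Sephadex LH-20, lyophilisation
Reagents that add atoms: none
Why: Hydrogenolysis of eight aryl and one alkyl benzyl ether over Pearlman's catalyst, the usual last step for benzylated proanthocyanidins; at 1 atm and rt the flavan C2–O1 bonds and the C4 diarylmethine should survive. Neutral conditions and argon protect the interflavan bond and the pyrogallol-type ring.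

## Compound list

1 | 2′,3′,4′-trihydroxyacetophenone (gallacetophenone) | CC(=O)c1ccc(O)c(O)c1O | starting material
2 | 1-[3,4-bis(benzyloxy)-2-hydroxyphenyl]ethanone | CC(=O)c1ccc(OCc2ccccc2)c(OCc2ccccc2)c1O | intermediate
3 | (E)-1-[3,4-bis(benzyloxy)-2-hydroxyphenyl]-3-(dimethylamino)prop-2-en-1-one | CN(C)/C=C/C(=O)c1ccc(OCc2ccccc2)c(OCc2ccccc2)c1O | intermediate
4 | 7,8-bis(benzyloxy)-4H-chromen-4-one | O=c1ccoc2c(OCc3ccccc3)c(OCc3ccccc3)ccc12 | intermediate
5 | 3,4-bis(benzyloxy)phenylboronic acid | OB(O)c1ccc(OCc2ccccc2)c(OCc2ccccc2)c1 | starting material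
6 | (2S)-7,8-bis(benzyloxy)-2-[3,4-bis(benzyloxy)phenyl]chroman-4-one | O=C1C[C@@H](c2ccc(OCc3ccccc3)c(OCc3ccccc3)c2)Oc2c(OCc3ccccc3)c(OCc3ccccc3)ccc21 | intermediate
7 | (2S)-7,8-bis(benzyloxy)-2-[3,4-bis(benzyloxy)phenyl]-2H-chromen-4-yl trifluoromethanesulfonate | FC(F)(F)S(=O)(=O)OC1=C[C@@H](c2ccc(OCc3ccccc3)c(OCc3ccccc3)c2)Oc2c(OCc3ccccc3)c(OCc3ccccc3)ccc21 | intermediate
8 | (+)-catechin, (2R,3S) | O[C@H]1Cc2c(O)cc(O)cc2O[C@@H]1c1ccc(O)c(O)c1 | starting material
9 | (2R,3S)-5,7-bis(benzyloxy)-2-[3,4-bis(benzyloxy)phenyl]chroman-3-ol | O[C@H]1Cc2c(OCc3ccccc3)cc(OCc3ccccc3)cc2O[C@@H]1c1ccc(OCc2ccccc2)c(OCc2ccccc2)c1 | intermediate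
10 | (2R,3S)-3,5,7-tris(benzyloxy)-2-[3,4-bis(benzyloxy)phenyl]chromane | c1ccccc1CO[C@H]1Cc2c(OCc3ccccc3)cc(OCc3ccccc3)cc2O[C@@H]1c1ccc(OCc2ccccc2)c(OCc2ccccc2)c1 | intermediate
11 | (2R,3S)-3,5,7-tris(benzyloxy)-2-[3,4-bis(benzyloxy)phenyl]-8-bromochromane | c1ccccc1CO[C@H]1Cc2c(OCc3ccccc3)cc(OCc3ccccc3)c(Br)c2O[C@@H]1c1ccc(OCc2ccccc2)c(OCc2ccccc2)c1 | intermediate
12 | 8-lithio derivative of 10 (aryllithium) | c1ccccc1CO[C@H]1Cc2c(OCc3ccccc3)cc(OCc3ccccc3)c([Li])c2O[C@@H]1c1ccc(OCc2ccccc2)c(OCc2ccccc2)c1 | intermediate
13 | 8-(chlorozincio) derivative of 10 (arylzinc chloride) | c1ccccc1CO[C@H]1Cc2c(OCc3ccccc3)cc(OCc3ccccc3)c([Zn]Cl)c2O[C@@H]1c1ccc(OCc2ccccc2)c(OCc2ccccc2)c1 | intermediate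
14 | (2S)-7,8-bis(benzyloxy)-2-[3,4-bis(benzyloxy)phenyl]-4-[(2R,3S)-3,5,7-tris(benzyloxy)-2-(3,4-bis(benzyloxy)phenyl)chroman-8-yl]-2H-chromene | c1ccccc1CO[C@H]1Cc2c(OCc3ccccc3)cc(OCc3ccccc3)c(C3=C[C@@H](c4ccc(OCc5ccccc5)c(OCc5ccccc5)c4)Oc4c(OCc5ccccc5)c(OCc5ccccc5)ccc43)c2O[C@@H]1c1ccc(OCc2ccccc2)c(OCc2ccccc2)c1 | intermediate
15 | (2S,3S,4S)-3-boranyl analogue of 16 (C3-alkylborane, BH2 in place of OH) | c5ccccc5COc1ccc(cc1OCc5ccccc5)[C@H]2Oc3c(ccc(OCc5ccccc5)c3OCc5ccccc5)[C@@H](c3c(OCc5ccccc5)cc(OCc5ccccc5)c4c3O[C@H](c3ccc(OCc5ccccc5)c(OCc5ccccc5)c3)[C@@H](OCc5ccccc5)C4)[C@@H]2B | intermediate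
16 | (2R,3S,4S)-7,8-bis(benzyloxy)-2-[3,4-bis(benzyloxy)phenyl]-4-[(2R,3S)-3,5,7-tris(benzyloxy)-2-(3,4-bis(benzyloxy)phenyl)chroman-8-yl]chroman-3-ol | c5ccccc5COc1ccc(cc1OCc5ccccc5)[C@H]2Oc3c(ccc(OCc5ccccc5)c3OCc5ccccc5)[C@@H](c3c(OCc5ccccc5)cc(OCc5ccccc5)c4c3O[C@H](c3ccc(OCc5ccccc5)c(OCc5ccccc5)c3)[C@@H](OCc5ccccc5)C4)[C@@H]2O | intermediate
17 | (2R,3S,4S)-2-(3,4-dihydroxyphenyl)-4-[(2R,3S)-2-(3,4-dihydroxyphenyl)-3,5,7-trihydroxychroman-8-yl]chromane-3,7,8-triol | Oc1ccc([C@H]2Oc3c(ccc(O)c3O)[C@@H](c3c(O)cc(O)c4c3O[C@H](c3ccc(O)c(O)c3)[C@@H](O)C4)[C@@H]2O)cc1O | target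

## Step count and least certain steps

Total: 10 steps. Longest linear sequence: 7 steps (steps 1, 2, 3, 4, 8, 9, 10, from 1). The catechin branch (steps 5–7) joins at step 8.

**Step 9 (key step).** Four things could go wrong.
- Facial selectivity may be poor if the twisted, chiral catechin ring on C4 counteracts the bias from C2.
- Addition to the crowded trisubstituted alkene may be slow.
- The C3 borane may β-eliminate with opening of the pyran ring.
- 14 may lose its C2 configuration before it reacts, by reversible ring opening of the 2H-chromene under light or acid.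

The fallback sets out from 6 and returns at 16, and forms the C4–C8 bond by the classical cationic route.
- 6 would be converted (TMSOTf, Et3N) into its trimethylsilyl enol ether F1.
- Epoxidation with dimethyldioxirane anti to the C2 aryl, then desilylation (Rubottom oxidation), should give the (2R,3R)-3-hydroxyflavanone F2.
- Borohydride reduction should give the (2R,3S,4R)-flavan-3,4-diol F3.
- Ionisation of the C4 hydroxyl of F3 with BF3·OEt2 in CH2Cl2 at −78 → 0 °C in the presence of excess 10 should give 16 by attack of C8 of 10 trans to the C3 hydroxyl.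
- This route gives up the fixed site and face of the main route, so the C6-linked and 4β isomers would have to be separated.

**Step 8.** Transmetalation and reductive elimination may be slow for the di-ortho-substituted arylzinc. Protodemetalation back to 10 would then compete, and prolonged heating endangers C2 of the product. The fallback sets out from 6 and from 12 (generated from 11 as in step 8) and returns at 14. 12 would be added to the ketone of 6 at −78 °C in the presence of LaCl3·2LiCl, which suppresses enolisation, to give the tertiary 4-aryl-flavan-4-ol F8 as a mixture of C4 epimers. Dehydration with the Burgess reagent (toluene, 50 °C) can occur only toward C3 and should give 14.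

**Step 4.** The enolate may undergo β-elimination of the phenoxide (ring opening to the chalcone), which would erase the C2 stereocentre, or triflation may be incomplete. The fallback sets out from 6 and returns at 14 and avoids the enolate, the triflate and the organozinc. 6 would be condensed with tosylhydrazine (MeOH, 50 °C) to the N-tosylhydrazone F7. F7 would then be coupled with 11 under Barluenga conditions (Pd2(dba)3, XPhos, LiOtBu, dioxane, 90 °C). Carbene insertion and β-hydride elimination toward C3 should give 14.

**Step 3.** Addition to the electron-rich 7,8-dialkoxychromone may be sluggish and protodeboronation of 5 would then compete. The ligand sense may be opposite to the analogy. The flavanone may partly racemise by base-mediated retro-oxa-Michael opening. The fallback sets out from 2 and returns at 6 and uses organocatalytic ring closure instead of arylation.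
- 2 would be doubly deprotonated (LiHMDS) and C-acylated with di-tert-butyl dicarbonate to give the tert-butyl β-ketoester F4.
- Knoevenagel condensation with commercial 3,4-bis(benzyloxy)benzaldehyde (piperidine, AcOH) should give the alkylidene β-ketoester F5.
- A cinchona-derived bifunctional thiourea, with the pseudo-enantiomer chosen for (2S), should close F5 by intramolecular oxa-Michael addition (toluene, −25 °C) to the trans flavanone-3-carboxylate F6.
- TsOH at 80 °C in the same flask should remove the ester to give 6.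

## Further compounds

F1 | step 9 | (2S)-7,8-bis(benzyloxy)-2-[3,4-bis(benzyloxy)phenyl]-4-(trimethylsilyloxy)-2H-chromene | C[Si](C)(C)OC1=C[C@@H](c2ccc(OCc3ccccc3)c(OCc3ccccc3)c2)Oc2c(OCc3ccccc3)c(OCc3ccccc3)ccc21
F2 | step 9 | (2R,3R)-7,8-bis(benzyloxy)-2-[3,4-bis(benzyloxy)phenyl]-3-hydroxychroman-4-one | c5ccccc5COc1ccc(cc1OCc5ccccc5)[C@H]2Oc3c(ccc(OCc5ccccc5)c3OCc5ccccc5)C(=O)[C@@H]2O
F3 | step 9 | (2R,3S,4R)-7,8-bis(benzyloxy)-2-[3,4-bis(benzyloxy)phenyl]chromane-3,4-diol | c5ccccc5COc1ccc(cc1OCc5ccccc5)[C@H]2Oc3c(ccc(OCc5ccccc5)c3OCc5ccccc5)[C@@H](O)[C@@H]2O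
F4 | step 3 | tert-butyl 3-[3,4-bis(benzyloxy)-2-hydroxyphenyl]-3-oxopropanoate | CC(C)(C)OC(=O)CC(=O)c1ccc(OCc2ccccc2)c(OCc2ccccc2)c1O
F5 | step 3 | tert-butyl 2-[3,4-bis(benzyloxy)-2-hydroxybenzoyl]-3-[3,4-bis(benzyloxy)phenyl]prop-2-enoate (alkene geometry as formed) | CC(C)(C)OC(=O)C(=Cc1ccc(OCc2ccccc2)c(OCc2ccccc2)c1)C(=O)c1ccc(OCc2ccccc2)c(OCc2ccccc2)c1O
F6 | step 3 | tert-butyl (2S,3R)-7,8-bis(benzyloxy)-2-[3,4-bis(benzyloxy)phenyl]-4-oxochromane-3-carboxylate (2,3-trans) | CC(C)(C)OC(=O)[C@@H]1[C@@H](c2ccc(OCc3ccccc3)c(OCc3ccccc3)c2)Oc2c(OCc3ccccc3)c(OCc3ccccc3)ccc2C1=O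
F7 | step 4 | N′-[(2S)-7,8-bis(benzyloxy)-2-[3,4-bis(benzyloxy)phenyl]chroman-4-ylidene]-4-methylbenzenesulfonohydrazide | Cc1ccc(cc1)S(=O)(=O)NN=C1C[C@@H](c2ccc(OCc3ccccc3)c(OCc3ccccc3)c2)Oc2c(OCc3ccccc3)c(OCc3ccccc3)ccc21
F8 | step 8 | (2S)-7,8-bis(benzyloxy)-2-[3,4-bis(benzyloxy)phenyl]-4-[(2R,3S)-3,5,7-tris(benzyloxy)-2-(3,4-bis(benzyloxy)phenyl)chroman-8-yl]chroman-4-ol (C4 epimers) | c1ccccc1CO[C@H]1Cc2c(OCc3ccccc3)cc(OCc3ccccc3)c(C3(O)C[C@@H](c4ccc(OCc5ccccc5)c(OCc5ccccc5)c4)Oc4c(OCc5ccccc5)c(OCc5ccccc5)ccc43)c2O[C@@H]1c1ccc(OCc2ccccc2)c(OCc2ccccc2)c1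
A1 | alternative 1 | (2R,3S)-7,8-bis(benzyloxy)-2-[3,4-bis(benzyloxy)phenyl]chroman-3-ol (tetra-O-benzylmesquitol) | c5ccccc5COc1ccc(cc1OCc5ccccc5)[C@H]2Oc3c(ccc(OCc5ccccc5)c3OCc5ccccc5)C[C@@H]2O
A2 | alternative 1 | (2R,3S)-7,8-bis(benzyloxy)-2-[3,4-bis(benzyloxy)phenyl]-4-(2-ethoxyethoxy)chroman-3-ol (C4 configuration not defined) | c5ccccc5COc1ccc(cc1OCc5ccccc5)[C@H]2Oc3c(ccc(OCc5ccccc5)c3OCc5ccccc5)C(OCCOCC)[C@@H]2O
A3 | alternative 2 | (E)-1-[3,4-bis(benzyloxy)phenyl]-3-[(2R,3S)-3,5,7-tris(benzyloxy)-2-(3,4-bis(benzyloxy)phenyl)chroman-8-yl]prop-2-en-1-one | c1ccccc1CO[C@H]1Cc2c(OCc3ccccc3)cc(OCc3ccccc3)c(/C=C/C(=O)c3ccc(OCc4ccccc4)c(OCc4ccccc4)c3)c2O[C@@H]1c1ccc(OCc2ccccc2)c(OCc2ccccc2)c1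
A4 | alternative 2 | [3,4-bis(benzyloxy)-2-(methoxymethoxy)phenyl]boronic acid | OB(O)c1ccc(OCc2ccccc2)c(OCc2ccccc2)c1OCOC
A5 | alternative 2 | (4S)-7,8-bis(benzyloxy)-2-[3,4-bis(benzyloxy)phenyl]-4-[(2R,3S)-3,5,7-tris(benzyloxy)-2-(3,4-bis(benzyloxy)phenyl)chroman-8-yl]-4H-chromene | c5ccccc5COc1ccc(cc1OCc5ccccc5)C1=C[C@H](c3c(OCc5ccccc5)cc(OCc5ccccc5)c4c3O[C@H](c3ccc(OCc5ccccc5)c(OCc5ccccc5)c3)[C@@H](OCc5ccccc5)C4)c2ccc(OCc5ccccc5)c(OCc5ccccc5)c2O1
A6 | alternative 3 | [3,4-bis(benzyloxy)-2-hydroxyphenyl][(2R,3S)-3,5,7-tris(benzyloxy)-2-(3,4-bis(benzyloxy)phenyl)chroman-8-yl]methanol (carbinol configuration not defined) | c1ccccc1CO[C@H]1Cc2c(OCc3ccccc3)cc(OCc3ccccc3)c(C(O)c3ccc(OCc4ccccc4)c(OCc4ccccc4)c3O)c2O[C@@H]1c1ccc(OCc2ccccc2)c(OCc2ccccc2)c1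
A7 | alternative 3 | 2,3-bis(benzyloxy)-6-{[(2R,3S)-3,5,7-tris(benzyloxy)-2-(3,4-bis(benzyloxy)phenyl)chroman-8-yl]methylidene}cyclohexa-2,4-dien-1-one (o-quinone methide) | O=C1C(OCc2ccccc2)=C(OCc2ccccc2)C=CC1=Cc1c(OCc2ccccc2)cc(OCc2ccccc2)c2c1O[C@H](c1ccc(OCc3ccccc3)c(OCc3ccccc3)c1)[C@@H](OCc1ccccc1)C2
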